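The cyclopentenone ring is opened at the bond between the ketone carbon C5 and the ester-bearing carbon C1. The feature exploited is the cis β-hydroxy ester array O–C2–C1–CO2Me on the five-membered ring. This array is a masked β-lactone, which makes the target a constitutional isomer of the monocyclic oxetan-2-one 9. The quaternary carbon of 9 carries the hexadecyl chain and a (Z)-methyl acrylate arm. Deprotonating 9 triggers a Dieckmann closure of C1 onto C5. The expelled methoxide then opens the strained lactone, so ring, C2–OH and CO2Me appear in one operation. The lactone blocks butenolide formation and β-elimination. C2 comes from a Sharpless epoxidation and a stereoretentive epoxide carbonylation.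

Key step: step 6

Remark: ring numbering is C1 = CH(CO2Me), C2 = C(OH)(C16H33), C3=C4, C5 = C=O; C1 is an epimerisable β-keto ester stereocentre, and the required (1R) epimer (CO2Me cis to the C2–OH, trans to the chain) is assumed to be the thermodynamically preferred one.

Step 1
Reactants: 1 1-bromohexadecane; 2 prop-2-yn-1-ol
Product: 4 2-methylideneoctadecan-1-ol (2-hexadecylprop-2-en-1-ol), via hexadecylmagnesium bromide 3 (not isolated)
Conditions: 1 (2.5 equiv), Mg, THF, reflux; then 2, CuI (10 mol %), THF, 0 °C → rt; H2O quench
Reagents that add atoms: none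
Why: Copper-catalysed carbomagnesiation of propargyl alcohol, in which the magnesium alkoxide directs the alkyl group to the internal alkyne carbon through a five-membered chelated vinylmagnesium species, so that protonolysis should give the 1,1-disubstituted allylic alcohol (no stereocentre formed).

Step 2
Reactants: 4 2-methylideneoctadecan-1-ol
Product: 5 [(2R)-2-hexadecyloxiran-2-yl]methanol
Conditions: Ti(OiPr)4 (5 mol %), D-(−)-DIPT (6 mol %), t-BuOOH, 4 Å MS, CH2Cl2, −20 °C
Reagents that add atoms: tert-butyl hydroperoxide, CC(C)(C)OO
Why: Sharpless asymmetric epoxidation under catalytic conditions, in which the D-(−)-tartrate/titanium catalyst selects the alkene face that leads to the (R)-epoxy alcohol (the L-(+)-tartrate gives the S series with 2-alkylallyl alcohols) and thereby sets the quaternary C–O stereocentre, the future C2.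

Step 3
Reactants: 5 [(2R)-2-hexadecyloxiran-2-yl]methanol
Product: 6 (2S)-2-hexadecyloxirane-2-carbaldehyde
Conditions: TEMPO (10 mol %), PhI(OAc)2, CH2Cl2, rt
Reagents that add atoms: none
Why: Oxoammonium (TEMPO/PhI(OAc)2) oxidation of the primary alcohol stops at the aldehyde and spares the epoxide, and the quaternary α-carbon cannot epimerise (the descriptor becomes S only through the CIP priority change).

Step 4
Reactants: 6 (2S)-2-hexadecyloxirane-2-carbaldehyde; 7 methyl 2-[bis(2,2,2-trifluoroethoxy)phosphoryl]acetate
Product: 8 methyl (2Z)-3-[(2R)-2-hexadecyloxiran-2-yl]prop-2-enoate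
Conditions: KHMDS, 18-crown-6, THF, −78 °C
Reagents that add atoms: none
Why: Still–Gennari variant of the Horner–Wadsworth–Emmons olefination, in which fast irreversible collapse of the kinetic adduct of the electron-poor phosphonate should give the (Z)-enoate, while the non-enolisable epoxy aldehyde keeps its configuration.

Step 5
Reactants: 8 methyl (2Z)-3-[(2R)-2-hexadecyloxiran-2-yl]prop-2-enoate
Product: 9 methyl (2Z)-3-[(2S)-2-hexadecyl-4-oxooxetan-2-yl]prop-2-enoate
Conditions: [(salph)Al(THF)2][Co(CO)4] (5 mol %), CO (60 bar), CPME, 50 °C
Reagents that add atoms: carbon monoxide, [C-]#[O+]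
Why: Ring-expansive carbonylation of a 2,2-disubstituted epoxide, in which the Lewis-acid-activated epoxide is opened by [Co(CO)4]− in SN2 fashion at the unsubstituted CH2, CO inserts and the aluminium alkoxide closes on the acyl-cobalt, so the quaternary C–O bond is never broken and the configuration is retained (descriptor S by priority change).

Step 6
Reactants: 9 methyl (2Z)-3-[(2S)-2-hexadecyl-4-oxooxetan-2-yl]prop-2-enoate
Product: 11 methyl (1R,2R)-2-hexadecyl-2-hydroxy-5-oxocyclopent-3-ene-1-carboxylate, via bicyclic keto-β-lactone 10 (not isolated)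
Conditions: LiHMDS (2.2 equiv), THF, −78 → −20 °C (9 added to the base); inverse quench into AcOH/THF, −78 °C
Reagents that add atoms: none
Why: Proposed new method: LiHMDS turns the oxetan-2-one CH2 into its lithium enolate, which adds to the (Z)-held methyl ester carbonyl and expels LiOMe (C5–C1 bond, keto-β-lactone 10), after which LiOMe attacks the strained lactone C=O and cleaves the acyl–O bond, so the step is overall a base-triggered isomerisation of 9 that is driven by release of four-ring strain and by formation of the β-keto ester enolate. The closest known reaction types are the Dieckmann condensation and the low-temperature trapping of β-lactone enolates by carbon electrophiles, but an intramolecular ester acylation of such an enolate coupled to an alkoxide relay is not established. The cyclopentenone ring closes in a 5-(enolexo)-exo-trig mode, and the only geometry open to it is the cis-fused bicyclo[3.2.0] frame. C2 is untouched because its C–O bond is never broken, and C1 is placed with its carboxyl carbon syn to the C2 oxygen by that ring fusion and should stay so after the quench, because the epimerisable β-keto ester prefers CO2Me anti to the hexadecyl chain and hydrogen-bonded to the C2–OH. The selectivity needed is C-acylation over β-elimination, butenolide formation and retro-aldol racemisation: in the four-membered enolate the C–O bond lies in the nodal plane of the π system, the tertiary oxygen stays acylated until the carbocycle exists, and the doubly deprotonated product is protonated at the alkoxide first in the cold inverse quench. Adding 9 to excess base secures fast and complete enolisation, which keeps the liberated methoxide away from unreacted lactone.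

Compound list
1 | 1-bromohexadecane | CCCCCCCCCCCCCCCCBr | starting material
2 | prop-2-yn-1-ol (propargyl alcohol) | C#CCO | starting material
3 | hexadecylmagnesium bromide | CCCCCCCCCCCCCCCC[Mg]Br | intermediate
4 | 2-methylideneoctadecan-1-ol (2-hexadecylprop-2-en-1-ol) | CCCCCCCCCCCCCCCCC(=C)CO | intermediate
5 | [(2R)-2-hexadecyloxiran-2-yl]methanol | CCCCCCCCCCCCCCCC[C@@]1(CO)CO1 | intermediate
6 | (2S)-2-hexadecyloxirane-2-carbaldehyde | CCCCCCCCCCCCCCCC[C@@]1(C=O)CO1 | intermediate
7 | methyl 2-[bis(2,2,2-trifluoroethoxy)phosphoryl]acetate | COC(=O)CP(=O)(OCC(F)(F)F)OCC(F)(F)F | starting material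
8 | methyl (2Z)-3-[(2R)-2-hexadecyloxiran-2-yl]prop-2-enoate | CCCCCCCCCCCCCCCC[C@@]1(/C=C\C(=O)OC)CO1 | intermediate
9 | methyl (2Z)-3-[(2S)-2-hexadecyl-4-oxooxetan-2-yl]prop-2-enoate | CCCCCCCCCCCCCCCC[C@@]1(/C=C\C(=O)OC)CC(=O)O1 | intermediate
10 | (1R,5R)-5-hexadecyl-6-oxabicyclo[3.2.0]hept-3-ene-2,7-dione (cis-fused keto-β-lactone) | CCCCCCCCCCCCCCCC[C@@]12C=CC(=O)[C@@H]1C(=O)O2 | intermediate
11 | methyl (1R,2R)-2-hexadecyl-2-hydroxy-5-oxocyclopent-3-ene-1-carboxylate | CCCCCCCCCCCCCCCC[C@@]1(O)C=CC(=O)[C@@H]1C(=O)OC | target

Total step count: 6. Longest linear sequence: 6 steps (1 → 11).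

Steps most likely to fail

1. Step 6. The C-acylation may be slower than ring-opening β-elimination or self-condensation of the lactone enolate on warming, or methoxide may attack lactone that is not yet enolised.
- The fallback is an open-chain Dieckmann condensation with the tertiary oxygen blocked as a silyl ether. It uses only known chemistry, forms the same C5–C1 bond, sets out from 5 and returns at 11.
- Etherification of 5 (NaH, PMBCl, Bu4NI, THF) should give the PMB-protected epoxide F1.
- Cobalt-catalysed methoxycarbonylation (Co2(CO)8, 3-hydroxypyridine, CO, MeOH/THF) should open it at CH2 to the β-hydroxy ester F2.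
- TESOTf/2,6-lutidine should give the tertiary TES ether F3.
- DDQ should release the primary alcohol F4, which is oxidised at once with Dess–Martin periodinane to the aldehyde F5 before it can lactonise.
- Still–Gennari olefination with 7 should give the (Z)-diester F6.
- LiHMDS in THF at −78 °C should close it to the TES-protected β-keto ester F7, and buffered HF·pyridine should then give 11.

2. Step 5. The catalyst may isomerise the epoxide in a Meinwald-type hydride shift, the cobaltate may add to the conjugated ester, or the intermediate aluminium alkoxide may transesterify onto the (Z)-ester before it closes on the acyl-cobalt.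
- The fallback carbonylates a simple, unconjugated epoxide first and builds the acrylate arm afterwards. It sets out from 5 and returns at 9.
- TBSCl/imidazole should give the silyl ether F8.
- The same bimetallic carbonylation should give the silyloxymethyl β-lactone F9.
- HF·pyridine should give the hydroxymethyl β-lactone F10.
- Dess–Martin periodinane should give the lactone aldehyde F11.
- Still–Gennari olefination with 7 at −78 °C should give 9.

3. Step 4. Z-selectivity may erode at the hindered α-quaternary aldehyde, or the phosphonate anion may attack the epoxide.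
- The fallback fixes the alkene geometry by syn hydrogenation instead of olefination. It sets out from 6 and returns at 8.
- Ohira–Bestmann homologation (dimethyl (1-diazo-2-oxopropyl)phosphonate, K2CO3, MeOH) should give the ethynyl epoxide F12.
- n-BuLi followed by ClCO2Me at −78 °C should give the alkynoate F13.
- Lindlar semihydrogenation (quinoline) should give 8.

Further compounds
F1 | step 6 | (2S)-2-hexadecyl-2-{[(4-methoxyphenyl)methoxy]methyl}oxirane | CCCCCCCCCCCCCCCC[C@@]1(COCc2ccc(OC)cc2)CO1
F2 | step 6 | methyl (3S)-3-hydroxy-3-{[(4-methoxyphenyl)methoxy]methyl}nonadecanoate | CCCCCCCCCCCCCCCC[C@@](O)(COCc1ccc(OC)cc1)CC(=O)OC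
F3 | step 6 | methyl (3S)-3-{[(4-methoxyphenyl)methoxy]methyl}-3-[(triethylsilyl)oxy]nonadecanoate | CCCCCCCCCCCCCCCC[C@@](O[Si](CC)(CC)CC)(COCc1ccc(OC)cc1)CC(=O)OC
F4 | step 6 | methyl (3S)-3-(hydroxymethyl)-3-[(triethylsilyl)oxy]nonadecanoate | CCCCCCCCCCCCCCCC[C@@](O[Si](CC)(CC)CC)(CO)CC(=O)OC
F5 | step 6 | methyl (3S)-3-formyl-3-[(triethylsilyl)oxy]nonadecanoate | CCCCCCCCCCCCCCCC[C@@](O[Si](CC)(CC)CC)(C=O)CC(=O)OC
F6 | step 6 | dimethyl (2Z,4S)-4-hexadecyl-4-[(triethylsilyl)oxy]hex-2-enedioate | CCCCCCCCCCCCCCCC[C@@](O[Si](CC)(CC)CC)(/C=C\C(=O)OC)CC(=O)OC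
F7 | step 6 | methyl (1R,2R)-2-hexadecyl-5-oxo-2-[(triethylsilyl)oxy]cyclopent-3-ene-1-carboxylate | CCCCCCCCCCCCCCCC[C@@]1(O[Si](CC)(CC)CC)C=CC(=O)[C@@H]1C(=O)OC
F8 | step 5 | tert-butyl{[(2S)-2-hexadecyloxiran-2-yl]methoxy}dimethylsilane | CCCCCCCCCCCCCCCC[C@@]1(CO[Si](C)(C)C(C)(C)C)CO1
F9 | step 5 | (4S)-4-{[(tert-butyldimethylsilyl)oxy]methyl}-4-hexadecyloxetan-2-one | CCCCCCCCCCCCCCCC[C@@]1(CO[Si](C)(C)C(C)(C)C)CC(=O)O1
F10 | step 5 | (4S)-4-hexadecyl-4-(hydroxymethyl)oxetan-2-one | CCCCCCCCCCCCCCCC[C@@]1(CO)CC(=O)O1
F11 | step 5 | (2S)-2-hexadecyl-4-oxooxetane-2-carbaldehyde | CCCCCCCCCCCCCCCC[C@@]1(C=O)CC(=O)O1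
F12 | step 4 | (2R)-2-ethynyl-2-hexadecyloxirane | CCCCCCCCCCCCCCCC[C@@]1(C#C)CO1
F13 | step 4 | methyl 3-[(2R)-2-hexadecyloxiran-2-yl]prop-2-ynoate | CCCCCCCCCCCCCCCC[C@@]1(C#CC(=O)OC)CO1
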